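**Plan**

1. Numbering (cembrane): C1 is the ring carbon bearing the 2-hydroxyprop-2-yl group (C15), then C2, the Z alkene C3=C4(Me), C5, C6, the oxirane C7–C8(Me), C9, C10 (OAc), the E alkene C11=C12(Me), C13, C14.
2. Retrosynthetic cuts, in order: acetate and silyl ether; ring bond C4–C5 (alkyl–alkenyl Suzuki); C5=C6 (Wittig), which turns C6 into a carbonyl tied to the C10 oxygen; the two oxirane C–O bonds; C9–C10 together with the lactone C–O (vinylogous aldol); C1–C2 (imide alkylation).
3. Enabling feature: C6, C7, C8, C9, C10 and the C10 oxygen form an unbroken six-atom run, so they can be drawn as a 4-methyl-5,6-dihydropyran-2-one with C6 as carbonyl. In that ring C7=C8 must be Z (hence a cis-oxirane), and the C10 stereocentre can steer an oxidant to the face that gives the syn C8–O/C10–O relationship.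
4. Forward order: the chain is joined at C1–C2, then at C9–C10 with closure of the temporary δ-lactone; the oxirane is fused onto the lactone; the lactone is unfolded by reduction and methylenation; the 14-membered carbocycle closes last at C4–C5.
5. Stereochemistry: C1 from the oxazolidinone auxiliary, C10 from a chiral copper catalyst, C7 and C8 relayed from C10 through the lactone; Z-C3=C4 from trans-hydroalumination/iodination and a stereoretentive coupling; E-C11=C12 from syn-carboalumination.

Key step: step 13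

Assumption: the sense of induction of the Tol-BINAP copper fluoride catalyst with this β,β-disubstituted enal is assumed; (S)-Tol-BINAP is written for the Si-face addition that gives (S)-C10, and (R)-Tol-BINAP replaces it, with nothing else changed, if the sense proves opposite.

**Route**

Step 1
Reactants: 1 but-2-yn-1-ol
Product: 3 (2Z)-3-iodobut-2-en-1-ol, via cyclic alkenylaluminate 2 (not isolated)
Conditions: NaAlH2(OCH2CH2OMe)2, THF, 0 °C to rt; EtOAc; then I2, THF, −78 to 0 °C
Reagents that add atoms: iodine, II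
Why: Hydroxyl-directed trans-hydroalumination of the propargylic alcohol places aluminium on the methyl-bearing carbon anti to the new C–H bond, and iodinolysis of the alkenyl–aluminium bond with retention fixes the Z-iodoalkene that later becomes C3=C4; no stereocentre is formed.

Step 2
Reactants: 3 (2Z)-3-iodobut-2-en-1-ol
Product: 4 (2Z)-1-bromo-3-iodobut-2-ene
Conditions: CBr4, PPh3, CH2Cl2, 0 °C
Reagents that add atoms: carbon tetrabromide, BrC(Br)(Br)Br
Why: Appel bromination replaces the primary allylic hydroxyl by SN2 displacement of the oxyphosphonium group and leaves the alkene geometry and the C–I bond untouched.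

Step 3
Reactants: 5 hex-5-ynoic acid; 6 (4S)-4-benzyl-1,3-oxazolidin-2-one
Product: 8 (4S)-4-benzyl-3-(hex-5-ynoyl)-1,3-oxazolidin-2-one, via mixed pivalic anhydride 7 (not isolated)
Conditions: t-BuCOCl, Et3N, THF, −20 °C; then LiCl, 6, −20 °C to rt
Reagents that add atoms: none
Why: N-Acylation of the oxazolidinone through the mixed pivalic anhydride under LiCl/Et3N activation is the standard mild route to N-acyl imides, proceeds at the less hindered carbonyl of the anhydride and tolerates the terminal alkyne.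

Step 4
Reactants: 8 (4S)-4-benzyl-3-(hex-5-ynoyl)-1,3-oxazolidin-2-one; 4 (2Z)-1-bromo-3-iodobut-2-ene
Product: 10 (4S)-4-benzyl-3-[(2R,4Z)-2-(but-3-yn-1-yl)-5-iodohex-4-enoyl]-1,3-oxazolidin-2-one, via sodium enolate 9 (not isolated)
Conditions: NaN(SiMe3)2, THF, −78 °C; then 4, −78 to −40 °C
Reagents that add atoms: none
Why: Evans asymmetric alkylation, in which the chelated sodium Z-enolate is attacked by the reactive allylic bromide on the face opposite the benzyl group, forms C1–C2 and sets C1 as R.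

Step 5
Reactants: 10 (4S)-4-benzyl-3-[(2R,4Z)-2-(but-3-yn-1-yl)-5-iodohex-4-enoyl]-1,3-oxazolidin-2-one
Product: 11 benzyl (2R,4Z)-2-(but-3-yn-1-yl)-5-iodohex-4-enoate
Conditions: BnOLi (from BnOH and n-BuLi), THF, −78 to 0 °C
Reagents that add atoms: benzyl alcohol, used as its lithium alkoxide, OCc1ccccc1
Why: Transesterification with lithium benzyloxide attacks the exocyclic imide carbonyl, releases the recoverable auxiliary and does not epimerise the non-activated α-centre C1.

Step 6
Reactants: 11 benzyl (2R,4Z)-2-(but-3-yn-1-yl)-5-iodohex-4-enoate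
Product: 13 (3R,5Z)-3-(but-3-yn-1-yl)-6-iodo-2-methylhept-5-en-2-ol, via methyl ketone 12 (not isolated)
Conditions: MeMgBr (excess), CeCl3 (anhydrous), THF, −78 to 0 °C
Reagents that add atoms: methylmagnesium bromide, C[Mg]Br
Why: Double Grignard addition to the ester builds the dimethylcarbinol at C15, the ketone 12 reacting on faster than the ester, while CeCl3 suppresses enolisation of 12 so that C1 keeps its configuration and the alkenyl iodide does not exchange with the Grignard reagent.

Step 7
Reactants: 13 (3R,5Z)-3-(but-3-yn-1-yl)-6-iodo-2-methylhept-5-en-2-ol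
Product: 14 {[(3R,5Z)-3-(but-3-yn-1-yl)-6-iodo-2-methylhept-5-en-2-yl]oxy}(triethyl)silane
Conditions: Et3SiOTf, 2,6-lutidine, CH2Cl2, −78 to 0 °C
Reagents that add atoms: triethylsilyl trifluoromethanesulfonate, CC[Si](CC)(CC)OS(=O)(=O)C(F)(F)F
Why: Silylation of a hindered tertiary alcohol with a silyl triflate and a hindered pyridine base is standard and masks the only protic group before the organoaluminium, hydride and Lewis-acid steps.

Step 8
Reactants: 14 {[(3R,5Z)-3-(but-3-yn-1-yl)-6-iodo-2-methylhept-5-en-2-yl]oxy}(triethyl)silane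
Product: 16 methyl (2E,6R,8Z)-9-iodo-3-methyl-6-{2-[(triethylsilyl)oxy]propan-2-yl}deca-2,8-dienoate, via alkenyldimethylalane 15 (not isolated)
Conditions: AlMe3, Cp2ZrCl2 (0.3 equiv), CH2Cl2, 0 °C to rt; excess AlMe3 removed in vacuo; then ClCO2Me, CH2Cl2, 0 °C to rt
Reagents that add atoms: trimethylaluminium, C[Al](C)C; methyl chloroformate, COC(=O)Cl
Why: Negishi zirconium-catalysed carboalumination adds methyl and aluminium syn across the terminal alkyne with aluminium on the terminal carbon, and acylation of the alkenylalane by the chloroformate with retention gives the E-enoate that carries C10, C11, C12 and its methyl group.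

Step 9
Reactants: 16 methyl (2E,6R,8Z)-9-iodo-3-methyl-6-{2-[(triethylsilyl)oxy]propan-2-yl}deca-2,8-dienoate
Product: 17 (2E,6R,8Z)-9-iodo-3-methyl-6-{2-[(triethylsilyl)oxy]propan-2-yl}deca-2,8-dien-1-ol
Conditions: i-Bu2AlH (2.5 equiv), CH2Cl2, −78 °C; aq potassium sodium tartrate
Reagents that add atoms: none
Why: 1,2-Reduction of the enoate with i-Bu2AlH at low temperature gives the allylic alcohol without affecting the alkene geometries, the C–I bond or the silyl ether.

Step 10
Reactants: 17 (2E,6R,8Z)-9-iodo-3-methyl-6-{2-[(triethylsilyl)oxy]propan-2-yl}deca-2,8-dien-1-ol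
Product: 18 (2E,6R,8Z)-9-iodo-3-methyl-6-{2-[(triethylsilyl)oxy]propan-2-yl}deca-2,8-dienal
Conditions: MnO2 (activated, excess), CH2Cl2, rt
Reagents that add atoms: none
Why: MnO2 oxidises the allylic alcohol selectively to the conjugated aldehyde under neutral conditions and preserves the E geometry.

Step 11
Reactants: 19 methyl 3-methylbut-2-enoate
Product: 21 {[(1Z)-1-methoxy-3-methylbuta-1,3-dien-1-yl]oxy}(trimethyl)silane, via lithium dienolate 20 (not isolated)
Conditions: LiN(i-Pr)2, THF, −78 °C; then Me3SiCl, −78 °C to rt; distillation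
Reagents that add atoms: chlorotrimethylsilane, C[Si](C)(C)Cl
Why: Kinetic γ-deprotonation of the β,β-dimethyl enoate by the lithium amide and O-silylation of the dienolate is the standard preparation of this silyl dienolate, whose ketene acetal geometry is of no consequence for the next step.

Step 12
Reactants: 18 (2E,6R,8Z)-9-iodo-3-methyl-6-{2-[(triethylsilyl)oxy]propan-2-yl}deca-2,8-dienal; 21 {[(1Z)-1-methoxy-3-methylbuta-1,3-dien-1-yl]oxy}(trimethyl)silane
Product: 23 (6S)-6-[(1E,5R,7Z)-8-iodo-2-methyl-5-{2-[(triethylsilyl)oxy]propan-2-yl}nona-1,7-dien-1-yl]-4-methyl-5,6-dihydro-2H-pyran-2-one, via copper aldolate 22 (not isolated)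
Conditions: Cu(OTf)2 (10 mol%), (S)-Tol-BINAP (11 mol%), Bu4N[Ph3SiF2] (20 mol%), THF; 18, 21 (2 equiv), −40 °C to rt; aq NH4Cl
Reagents that add atoms: none
Why: In this catalytic asymmetric vinylogous Mukaiyama aldol reaction fluoride turns the silyl dienolate into a Tol-BINAP-bound dienolate of monovalent copper that adds through its γ-carbon to the Si face of the enal (forming C9–C10 and setting C10 as S under catalyst control), and because the dienolate reacts in its s-cis form the copper alkoxide and the ester lie cis on the new C7=C8 bond and close to the δ-lactone with loss of methoxide, which turns the catalyst over.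

Step 13
Reactants: 23 (6S)-6-[(1E,5R,7Z)-8-iodo-2-methyl-5-{2-[(triethylsilyl)oxy]propan-2-yl}nona-1,7-dien-1-yl]-4-methyl-5,6-dihydro-2H-pyran-2-one
Product: 25 trans-epoxy lactone (1R,4S,6R)-4-[(1E,5R,7Z)-8-iodo-2-methyl-5-{2-[(triethylsilyl)oxy]propan-2-yl}nona-1,7-dien-1-yl]-6-methyl-3,7-dioxabicyclo[4.1.0]heptan-2-one, via peroxy enolate 24 (not isolated)
Conditions: t-BuOOH (anhydrous, in decane, 5 equiv), DBU (1.5 equiv), CH2Cl2, 0 °C to rt
Reagents that add atoms: tert-butyl hydroperoxide, CC(C)(C)OO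
Why: DBU deprotonates t-BuOOH, the tert-butylperoxide anion undergoes Michael addition at C8 (the β-carbon of the unsaturated lactone) to give peroxy enolate 24 with the new C8–O bond, and the enolate carbon C7 then attacks the proximal peroxide oxygen and expels tert-butoxide, forming the C7–O bond. The closest known reaction type is the Weitz–Scheffer nucleophilic epoxidation of α,β-unsaturated δ-lactones (6-substituted 5,6-dihydropyran-2-ones) with DBU and anhydrous t-BuOOH, which delivers the oxirane trans to the substituent on the carbinol carbon. The oxirane closes by a 3-exo-tet displacement at oxygen, and because the C7–C8 bond is part of the six-membered ring it cannot rotate in 24, so the new ring is necessarily cis-fused and C6 and C9 end up cis on it. C8 is set by the C10 stereocentre, since the peroxide approaches axially on the face of the half-chair opposite the pseudo-equatorial alkenyl group, which gives the trans epoxy lactone and hence the syn C8–O/C10–O pair of the target, and C7 is set by C8 because closure is only possible on the face that carries the peroxide. The step needs site selectivity, which comes from C7=C8 being the only alkene conjugated to a carbonyl (the C11=C12 alkene and the iodoalkene do not react with a nucleophilic oxidant), face selectivity, which comes from C10, and freedom from γ-deprotonation at C9 with eliminative opening of the allylic lactone, which the weakly basic peroxide in an aprotic solvent is expected to provide.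

Step 14
Reactants: 25 trans-epoxy lactone
Product: 26 epoxy lactol (1R,4S,6R)-4-[(1E,5R,7Z)-8-iodo-2-methyl-5-{2-[(triethylsilyl)oxy]propan-2-yl}nona-1,7-dien-1-yl]-6-methyl-3,7-dioxabicyclo[4.1.0]heptan-2-ol (both C2 epimers)
Conditions: i-Bu2AlH (1.1 equiv), CH2Cl2, −78 °C; aq potassium sodium tartrate
Reagents that add atoms: none
Why: Partial reduction of a lactone with one equivalent of i-Bu2AlH at −78 °C stops at the aluminium hemiacetal and gives the lactol on work-up, the oxirane and the iodoalkene being inert at this temperature.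

Step 15
Reactants: 26 epoxy lactol
Product: 28 (2S,3E,7R,9Z)-1-[(2R,3S)-3-ethenyl-2-methyloxiran-2-yl]-10-iodo-4-methyl-7-{2-[(triethylsilyl)oxy]propan-2-yl}undeca-3,9-dien-2-ol, via open-chain epoxy aldehyde 27 (not isolated)
Conditions: Ph3PCH3Br (4 equiv), KN(SiMe3)2 (3.8 equiv), THF, 0 °C; then 26, 0 °C to rt
Reagents that add atoms: methyltriphenylphosphonium bromide, used as its ylide, C[P+](c1ccccc1)(c1ccccc1)c1ccccc1.[Br-]
Why: Wittig methylenation of the lactol through its hydroxy aldehyde tautomer 27 adds C5 and unfolds the ring, freeing the C10 hydroxyl, while the non-enolisable oxiranyl aldehyde keeps the configuration at C7.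

Step 16
Reactants: 28 vinyl oxirane with free C10 hydroxyl and Z-iodoalkene
Product: 30 (1R,3S,4E,8R,10Z,14S)-1,5,11-trimethyl-8-{2-[(triethylsilyl)oxy]propan-2-yl}-15-oxabicyclo[12.1.0]pentadeca-4,10-dien-3-ol, via B-alkyl-9-BBN borane 29 (not isolated)
Conditions: 9-BBN-H (2.5 equiv), THF, 0 °C to rt; H2O; then slow addition to PdCl2(dppf) (20 mol%; dppf = 1,1'-bis(diphenylphosphino)ferrocene), AsPh3, Cs2CO3, DMF/THF/H2O, 45 °C, final 1 mM
Reagents that add atoms: none
Why: Anti-Markovnikov hydroboration of the only monosubstituted alkene by 9-BBN-H (boron on C5) followed by intramolecular B-alkyl Suzuki–Miyaura coupling with the Z-iodoalkene under high dilution forms C4–C5 with retention of the alkene geometry and closes the 14-membered carbocycle without creating a stereocentre.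

Step 17
Reactants: 30 macrocyclic epoxy alcohol, C15 triethylsilyl ether
Product: 31 (1R,3S,4E,8R,10Z,14S)-8-(2-hydroxypropan-2-yl)-1,5,11-trimethyl-15-oxabicyclo[12.1.0]pentadeca-4,10-dien-3-ol
Conditions: Bu4NF, THF, rt to 40 °C
Reagents that add atoms: none
Why: Fluoride-induced cleavage of the tertiary triethylsilyl ether runs under basic conditions that leave the acid-sensitive trisubstituted oxirane intact, and is placed before acetylation so that no ester is exposed to fluoride.

Step 18
Reactants: 31 macrocyclic epoxy diol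
Product: 32 (1R,3S,4E,8R,10Z,14S)-8-(2-hydroxypropan-2-yl)-1,5,11-trimethyl-15-oxabicyclo[12.1.0]pentadeca-4,10-dien-3-yl acetate (CNP0254503.1)
Conditions: Ac2O (1.5 equiv), pyridine, DMAP (cat.), CH2Cl2, 0 °C
Reagents that add atoms: acetic anhydride, CC(=O)OC(C)=O
Why: Pyridine/DMAP-mediated acylation is selective for the secondary allylic C10 hydroxyl because the tertiary C15 hydroxyl is far less reactive towards acetic anhydride at 0 °C, and C10 keeps its configuration since only the O–H bond is broken.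

**Compound list**

1 | but-2-yn-1-ol | CC#CCO | starting material
2 | sodium 2,2-bis(2-methoxyethoxy)-3-methyl-2,5-dihydro-1,2-oxaaluminol-2-uide (cyclic alkenylaluminate; Al bound to the methyl-bearing alkene carbon and to the alcohol oxygen) | CC1=CCO[Al-]1(OCCOC)OCCOC.[Na+] | intermediate
3 | (2Z)-3-iodobut-2-en-1-ol | OC/C=C(/C)I | intermediate
4 | (2Z)-1-bromo-3-iodobut-2-ene | BrC/C=C(/C)I | intermediate
5 | hex-5-ynoic acid | C#CCCCC(=O)O | starting material
6 | (4S)-4-benzyl-1,3-oxazolidin-2-one | O=C1N[C@@H](Cc2ccccc2)CO1 | starting material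
7 | hex-5-ynoic pivalic anhydride | C#CCCCC(=O)OC(=O)C(C)(C)C | intermediate
8 | (4S)-4-benzyl-3-(hex-5-ynoyl)-1,3-oxazolidin-2-one | C#CCCCC(=O)N1[C@@H](Cc2ccccc2)COC1=O | intermediate
9 | sodium Z-enolate of 8 (enolate oxygen cis to the alkyl chain) | C#CCC/C=C(\[O-])N1[C@@H](Cc2ccccc2)COC1=O.[Na+] | intermediate
10 | (4S)-4-benzyl-3-[(2R,4Z)-2-(but-3-yn-1-yl)-5-iodohex-4-enoyl]-1,3-oxazolidin-2-one | C#CCC[C@@H](C(=O)N1[C@@H](Cc2ccccc2)COC1=O)C/C=C(/C)I | intermediate
11 | benzyl (2R,4Z)-2-(but-3-yn-1-yl)-5-iodohex-4-enoate | C#CCC[C@@H](C(=O)OCc1ccccc1)C/C=C(/C)I | intermediate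
12 | (3R,5Z)-3-(but-3-yn-1-yl)-6-iodohept-5-en-2-one | C#CCC[C@@H](C(C)=O)C/C=C(/C)I | intermediate
13 | (3R,5Z)-3-(but-3-yn-1-yl)-6-iodo-2-methylhept-5-en-2-ol | C#CCC[C@@H](C(C)(C)O)C/C=C(/C)I | intermediate
14 | {[(3R,5Z)-3-(but-3-yn-1-yl)-6-iodo-2-methylhept-5-en-2-yl]oxy}(triethyl)silane | C#CCC[C@@H](C(C)(C)O[Si](CC)(CC)CC)C/C=C(/C)I | intermediate
15 | dimethyl[(1E,5R,7Z)-8-iodo-2-methyl-5-{2-[(triethylsilyl)oxy]propan-2-yl}nona-1,7-dien-1-yl]alane | C[Al](C)/C=C(\C)CC[C@@H](C(C)(C)O[Si](CC)(CC)CC)C/C=C(/C)I | intermediate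
16 | methyl (2E,6R,8Z)-9-iodo-3-methyl-6-{2-[(triethylsilyl)oxy]propan-2-yl}deca-2,8-dienoate | COC(=O)/C=C(\C)CC[C@@H](C(C)(C)O[Si](CC)(CC)CC)C/C=C(/C)I | intermediate
17 | (2E,6R,8Z)-9-iodo-3-methyl-6-{2-[(triethylsilyl)oxy]propan-2-yl}deca-2,8-dien-1-ol | OC/C=C(\C)CC[C@@H](C(C)(C)O[Si](CC)(CC)CC)C/C=C(/C)I | intermediate
18 | (2E,6R,8Z)-9-iodo-3-methyl-6-{2-[(triethylsilyl)oxy]propan-2-yl}deca-2,8-dienal | O=C/C=C(\C)CC[C@@H](C(C)(C)O[Si](CC)(CC)CC)C/C=C(/C)I | intermediate
19 | methyl 3-methylbut-2-enoate | COC(=O)C=C(C)C | starting material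
20 | lithium 1-methoxy-3-methylbuta-1,3-dien-1-olate | C=C(C)/C=C(\[O-])OC.[Li+] | intermediate
21 | {[(1Z)-1-methoxy-3-methylbuta-1,3-dien-1-yl]oxy}(trimethyl)silane | C=C(C)/C=C(\O[Si](C)(C)C)OC | intermediate
22 | copper alkoxide of methyl (2Z,5S,6E,10R,12Z)-5-hydroxy-13-iodo-3,7-dimethyl-10-{2-[(triethylsilyl)oxy]propan-2-yl}tetradeca-2,6,12-trienoate (Tol-BINAP on copper not drawn) | COC(=O)/C=C(C)\C[C@H](O[Cu])/C=C(\C)CC[C@@H](C(C)(C)O[Si](CC)(CC)CC)C/C=C(/C)I | intermediate
23 | (6S)-6-[(1E,5R,7Z)-8-iodo-2-methyl-5-{2-[(triethylsilyl)oxy]propan-2-yl}nona-1,7-dien-1-yl]-4-methyl-5,6-dihydro-2H-pyran-2-one | O=C1C=C(C)C[C@H](O1)/C=C(\C)CC[C@@H](C(C)(C)O[Si](CC)(CC)CC)C/C=C(/C)I | intermediate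
24 | 1,8-diazabicyclo[5.4.0]undec-7-enium (4R,6S)-4-(tert-butylperoxy)-6-[(1E,5R,7Z)-8-iodo-2-methyl-5-{2-[(triethylsilyl)oxy]propan-2-yl}nona-1,7-dien-1-yl]-4-methyl-5,6-dihydro-4H-pyran-2-olate | CC(C)(C)OO[C@]1(C)C[C@H](OC([O-])=C1)/C=C(\C)CC[C@@H](C(C)(C)O[Si](CC)(CC)CC)C/C=C(/C)I.C1CCC2=[NH+]CCCN2CC1 | intermediate
25 | (1R,4S,6R)-4-[(1E,5R,7Z)-8-iodo-2-methyl-5-{2-[(triethylsilyl)oxy]propan-2-yl}nona-1,7-dien-1-yl]-6-methyl-3,7-dioxabicyclo[4.1.0]heptan-2-one | O=C1[C@@H]2O[C@]2(C)C[C@H](O1)/C=C(\C)CC[C@@H](C(C)(C)O[Si](CC)(CC)CC)C/C=C(/C)I | intermediate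
26 | (1R,4S,6R)-4-[(1E,5R,7Z)-8-iodo-2-methyl-5-{2-[(triethylsilyl)oxy]propan-2-yl}nona-1,7-dien-1-yl]-6-methyl-3,7-dioxabicyclo[4.1.0]heptan-2-ol, both C2 epimers | OC1[C@@H]2O[C@]2(C)C[C@H](O1)/C=C(\C)CC[C@@H](C(C)(C)O[Si](CC)(CC)CC)C/C=C(/C)I | intermediate
27 | (2R,3R)-3-[(2S,3E,7R,9Z)-2-hydroxy-10-iodo-4-methyl-7-{2-[(triethylsilyl)oxy]propan-2-yl}undeca-3,9-dien-1-yl]-3-methyloxirane-2-carbaldehyde | O=C[C@@H]1O[C@]1(C)C[C@H](O)/C=C(\C)CC[C@@H](C(C)(C)O[Si](CC)(CC)CC)C/C=C(/C)I | intermediate
28 | (2S,3E,7R,9Z)-1-[(2R,3S)-3-ethenyl-2-methyloxiran-2-yl]-10-iodo-4-methyl-7-{2-[(triethylsilyl)oxy]propan-2-yl}undeca-3,9-dien-2-ol | C=C[C@@H]1O[C@]1(C)C[C@H](O)/C=C(\C)CC[C@@H](C(C)(C)O[Si](CC)(CC)CC)C/C=C(/C)I | intermediate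
29 | B-alkyl borane: 28 with its ethenyl group converted into CH2CH2 bound to the boron of 9-borabicyclo[3.3.1]nonane (drawn with free C10 hydroxyl) | C1CCC2CCCC1B2CC[C@@H]1O[C@]1(C)C[C@H](O)/C=C(\C)CC[C@@H](C(C)(C)O[Si](CC)(CC)CC)C/C=C(/C)I | intermediate
30 | (1R,3S,4E,8R,10Z,14S)-1,5,11-trimethyl-8-{2-[(triethylsilyl)oxy]propan-2-yl}-15-oxabicyclo[12.1.0]pentadeca-4,10-dien-3-ol | O[C@@H]1/C=C(\C)CC[C@@H](C(C)(C)O[Si](CC)(CC)CC)C/C=C(/C)CC[C@@H]2O[C@]2(C)C1 | intermediate
31 | (1R,3S,4E,8R,10Z,14S)-8-(2-hydroxypropan-2-yl)-1,5,11-trimethyl-15-oxabicyclo[12.1.0]pentadeca-4,10-dien-3-ol | O[C@@H]1/C=C(\C)CC[C@@H](C(C)(C)O)C/C=C(/C)CC[C@@H]2O[C@]2(C)C1 | intermediate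
32 | (1R,3S,4E,8R,10Z,14S)-8-(2-hydroxypropan-2-yl)-1,5,11-trimethyl-15-oxabicyclo[12.1.0]pentadeca-4,10-dien-3-yl acetate (CNP0254503.1) | CC(=O)O[C@@H]1/C=C(\C)CC[C@@H](C(C)(C)O)C/C=C(/C)CC[C@@H]2O[C@]2(C)C1 | target

**Step count and risks**

Total step count: 18. Longest linear sequence: 16 steps (steps 1, 2, 4 to 10 and 12 to 18, from but-2-yn-1-ol).

Most likely to fail, step 16. Transmetalation of the hindered borate at millimolar concentration may be too slow, so that oligomerisation or reduction of the iodoalkene takes over, and the hydroxyborate may instead displace the neighbouring oxirane oxygen in a 1,3-elimination. The fallback separates the two events and changes the organometal; it sets out from 28 and comes back at 31. Vinyl oxirane 28 is silylated at the C10 hydroxyl (Et3SiCl, imidazole, CH2Cl2) to give the bis(triethylsilyl) ether F1. Hydroboration with 9-BBN-H followed by oxidation with NaBO3 gives the primary C5 alcohol F2, and I2, PPh3 and imidazole convert it into the primary iodide F3. LiCl-promoted insertion of zinc dust into the alkyl C–I bond (the alkenyl iodide is inert at room temperature) and intramolecular Negishi coupling under Pd(OAc)2/SPhos at high dilution give the macrocyclic bis(triethylsilyl) ether F4. Bu4NF as in step 17 then removes both silyl groups and returns diol 31.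

Second, step 12. The copper dienolate may add with poor face selectivity to a β,β-disubstituted enal, or react through its s-trans form so that an E-configured open-chain aldol accumulates that cannot lactonise. The fallback builds the lactone by allylboration and metathesis; it sets out from 18 and comes back at 23. Enal 18 is treated with the 2-methylallyl(diisopinocampheyl)borane made from (−)-Ipc2BOMe and 2-methylallylmagnesium chloride (Brown allylboration, Et2O, −78 °C, NaBO3 work-up). By analogy with the parent allyl reagent this is expected to add to the Si face and give the (S)-homoallylic alcohol F5. Acryloyl chloride and Et3N give the acrylate F6. Ring-closing metathesis with the second-generation Grubbs catalyst RuCl2(=CHPh)(PCy3)(H2IMes) in toluene at 80 °C joins the acrylate and the 1,1-disubstituted alkene, forms C7=C8 inside the ring and returns lactone 23.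

Third, step 13. Michael addition of the peroxide to the β,β-disubstituted acceptor may be slow enough for γ-deprotonation at C9 and eliminative opening of the allylic lactone to compete, and the methyl group on C8 may erode the preference for attack anti to the C10 substituent. The fallback unfolds the lactone, epoxidises under reagent control and refolds; it sets out from 23 and comes back at 25. Lactone 23 is reduced with excess i-Bu2AlH to the Z-allylic diol F7. Sharpless asymmetric epoxidation (Ti(Oi-Pr)4, L-(+)-diethyl tartrate, t-BuOOH, 4 Å sieves, CH2Cl2, −20 °C) epoxidises the primary Z-allylic alcohol to the epoxy diol F8 with C7 S and C8 R. The C10 carbinol, a secondary allylic alcohol with a cis β-methyl group, is expected to react far more slowly. TEMPO with PhI(OAc)2 oxidises the primary alcohol, and the resulting lactol 26 is oxidised on in the same flask to epoxy lactone 25.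

**Further compounds**

F1 | step 16 | C10 triethylsilyl ether of 28: {[(2S,3E,7R,9Z)-1-[(2R,3S)-3-ethenyl-2-methyloxiran-2-yl]-10-iodo-4-methyl-7-{2-[(triethylsilyl)oxy]propan-2-yl}undeca-3,9-dien-2-yl]oxy}(triethyl)silane | C=C[C@@H]1O[C@]1(C)C[C@H](O[Si](CC)(CC)CC)/C=C(\C)CC[C@@H](C(C)(C)O[Si](CC)(CC)CC)C/C=C(/C)I
F2 | step 16 | primary C5 alcohol: F1 with its ethenyl group converted into CH2CH2OH | OCC[C@@H]1O[C@]1(C)C[C@H](O[Si](CC)(CC)CC)/C=C(\C)CC[C@@H](C(C)(C)O[Si](CC)(CC)CC)C/C=C(/C)I
F3 | step 16 | primary C5 iodide: F1 with its ethenyl group converted into CH2CH2I | ICC[C@@H]1O[C@]1(C)C[C@H](O[Si](CC)(CC)CC)/C=C(\C)CC[C@@H](C(C)(C)O[Si](CC)(CC)CC)C/C=C(/C)I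
F4 | step 16 | macrocyclic bis(triethylsilyl) ether of diol 31 | CC[Si](CC)(CC)O[C@@H]1/C=C(\C)CC[C@@H](C(C)(C)O[Si](CC)(CC)CC)C/C=C(/C)CC[C@@H]2O[C@]2(C)C1
F5 | step 12 | (4S,5E,9R,11Z)-12-iodo-2,6-dimethyl-9-{2-[(triethylsilyl)oxy]propan-2-yl}trideca-1,5,11-trien-4-ol | C=C(C)C[C@H](O)/C=C(\C)CC[C@@H](C(C)(C)O[Si](CC)(CC)CC)C/C=C(/C)I
F6 | step 12 | (4S,5E,9R,11Z)-12-iodo-2,6-dimethyl-9-{2-[(triethylsilyl)oxy]propan-2-yl}trideca-1,5,11-trien-4-yl prop-2-enoate | C=CC(=O)O[C@@H](CC(C)=C)/C=C(\C)CC[C@@H](C(C)(C)O[Si](CC)(CC)CC)C/C=C(/C)I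
F7 | step 13 | (2Z,5S,6E,10R,12Z)-13-iodo-3,7-dimethyl-10-{2-[(triethylsilyl)oxy]propan-2-yl}tetradeca-2,6,12-triene-1,5-diol | OC/C=C(C)\C[C@H](O)/C=C(\C)CC[C@@H](C(C)(C)O[Si](CC)(CC)CC)C/C=C(/C)I
F8 | step 13 | (2S,3E,7R,9Z)-1-[(2R,3S)-3-(hydroxymethyl)-2-methyloxiran-2-yl]-10-iodo-4-methyl-7-{2-[(triethylsilyl)oxy]propan-2-yl}undeca-3,9-dien-2-ol | OC[C@@H]1O[C@]1(C)C[C@H](O)/C=C(\C)CC[C@@H](C(C)(C)O[Si](CC)(CC)CC)C/C=C(/C)I
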